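**Retrosynthetic overview**

- The strategy rests on a local repeat in the chain. The central C9H=C10H double bond carries the same unit –CH=C(CH3)–CH=CH–CH=C(CH3)– on both sides (C8 to C3 and C11 to C16). One copy ends at the acetyl carbon C2, the other at the alkyne C17≡C18 on ring A, the only ring, a 4-hydroxy-2,6,6-trimethylcyclohexene.
- Key disconnections are the two sp2–sp2 single bonds C8–C9 and C10–C11. They lead to an iodotrienone, an (E)-vinylene carrying tin at one end and boron at the other, and an iodotrienynol of ring A, joined in one flask by Stille and then Suzuki–Miyaura coupling.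
- Both iodotrienes grow from one C4 iodo-enal (carboalumination–iodination of propargyl alcohol, then oxidation). Two Wittig reactions give the ketone piece; a Horner–Wadsworth–Emmons reaction with a C15 ring phosphonate gives the ring piece. The phosphonate comes from (4R,6R)-actinol by enol triflate formation and Sonogashira coupling.
- No ring is formed. Ring A and its (R)-carbinol centre come intact from actinol, and all seven E alkenes are fixed in the three pieces before the coupling.

Key step: step 13

Remark on the chemistry: the chain is numbered from the acetyl methyl (C1) to the ring-bound alkyne carbon (C18); (4R,6R)-actinol, (E)-3-methylpent-2-en-4-yn-1-ol and the ethynyl pinacol boronate are assumed to be commercial.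

**Route**

Step 1
Reactants: 1 propargyl alcohol
Product: 3 (E)-3-iodo-2-methylprop-2-en-1-ol, via alkenylalane 2 (not isolated)
Conditions: Me3Al (3 equiv), Cp2ZrCl2 (0.25 equiv), CH2Cl2, 0 °C to rt; then I2, THF, −30 to 0 °C; aqueous work-up
Reagents that add atoms: trimethylaluminium, C[Al](C)C; iodine, II
Why: Zirconium-catalysed carboalumination (Negishi) adds CH3 and aluminium syn across the alkyne with the methyl on the internal carbon, and iodinolysis of the C–Al bond with retention should give the E iodoalkene.

Step 2
Reactants: 3 (E)-3-iodo-2-methylprop-2-en-1-ol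
Product: 4 (E)-3-iodo-2-methylprop-2-enal
Conditions: activated MnO2 (excess), CH2Cl2, rt, dark; filtered and used as a solution
Reagents that add atoms: none
Why: MnO2 oxidation of an allylic alcohol should stop at the enal and leave the vinyl iodide and the alkene geometry untouched.

Step 3
Reactants: 4 (E)-3-iodo-2-methylprop-2-enal
Product: 5 (2E,4E)-5-iodo-4-methylpenta-2,4-dienal
Conditions: Ph3P=CHCHO (1.05 equiv), toluene, 70 °C, dark
Reagents that add atoms: (triphenylphosphoranylidene)acetaldehyde, O=CC=P(c1ccccc1)(c1ccccc1)c1ccccc1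
Why: Wittig olefination with the stabilised formyl ylide should give the E dienal, and a near-stoichiometric charge of ylide at moderate temperature should hold back a second homologation.

Step 4
Reactants: 5 (2E,4E)-5-iodo-4-methylpenta-2,4-dienal
Product: 6 (3E,5E,7E)-8-iodo-3,7-dimethylocta-3,5,7-trien-2-one
Conditions: Ph3P=C(CH3)C(O)CH3 (1.5 equiv), toluene, 90 °C, dark
Reagents that add atoms: 3-(triphenylphosphoranylidene)butan-2-one, CC(=O)C(C)=P(c1ccccc1)(c1ccccc1)c1ccccc1
Why: Wittig reaction of the stabilised acyl ylide with an aldehyde is under thermodynamic control and should give the E trisubstituted enone without touching the vinyl iodide.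

Step 5
Reactants: 7 (4R,6R)-actinol ((4R,6R)-4-hydroxy-2,2,6-trimethylcyclohexanone)
Product: 8 (4R,6R)-4-(tert-butyldimethylsilyloxy)-2,2,6-trimethylcyclohexanone
Conditions: TBSCl, imidazole, DMF, rt
Reagents that add atoms: tert-butyldimethylsilyl chloride, CC(C)(C)[Si](C)(C)Cl
Why: Silylation of the secondary alcohol masks the hydroxyl for the enolate chemistry and does not touch the carbinol centre.

Step 6
Reactants: 8 (4R,6R)-4-(tert-butyldimethylsilyloxy)-2,2,6-trimethylcyclohexanone
Product: 10 (R)-4-(tert-butyldimethylsilyloxy)-2,6,6-trimethylcyclohex-1-en-1-yl trifluoromethanesulfonate, via lithium enolate 9 (not isolated)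
Conditions: LiN(i-Pr)2, THF, −78 °C; then PhNTf2, −78 °C to rt; aq NH4Cl
Reagents that add atoms: N-phenylbis(trifluoromethanesulfonimide), O=S(=O)(N(c1ccccc1)S(=O)(=O)C(F)(F)F)C(F)(F)F; lithium diisopropylamide, [Li+].CC(C)[N-]C(C)C (lithium of 9 only)
Why: The ketone has an α-hydrogen only at C6 (C2 is quaternary), so deprotonation and O-triflation of the enolate should give the single tetrasubstituted enol triflate, while the silyloxy-bearing carbon, remote from the carbonyl, keeps its R configuration.

Step 7
Reactants: 10 (R)-4-(tert-butyldimethylsilyloxy)-2,6,6-trimethylcyclohex-1-en-1-yl trifluoromethanesulfonate; 11 (E)-3-methylpent-2-en-4-yn-1-ol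
Product: 12 (E)-5-[(R)-4-(tert-butyldimethylsilyloxy)-2,6,6-trimethylcyclohex-1-en-1-yl]-3-methylpent-2-en-4-yn-1-ol
Conditions: Pd(PPh3)4 (5 mol %), CuI (10 mol %), i-Pr2NH, DMF, rt
Reagents that add atoms: none
Why: Sonogashira coupling of an alkenyl triflate with a terminal alkyne tolerates the free primary alcohol and the silyl ether and carries the E alkene of 11 into the product unchanged.

Step 8
Reactants: 12 (E)-5-[(R)-4-(tert-butyldimethylsilyloxy)-2,6,6-trimethylcyclohex-1-en-1-yl]-3-methylpent-2-en-4-yn-1-ol
Product: 13 tert-butyl{[(R)-4-((E)-5-bromo-3-methylpent-3-en-1-yn-1-yl)-3,5,5-trimethylcyclohex-3-en-1-yl]oxy}dimethylsilane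
Conditions: CBr4, PPh3, CH2Cl2, −20 to 0 °C; filtered through silica and used crude
Reagents that add atoms: carbon tetrabromide, BrC(Br)(Br)Br
Why: Appel bromination converts the primary allylic alcohol into the bromide under neutral conditions that the silyl ether withstands, and the low temperature should prevent allylic transposition.

Step 9
Reactants: 13 tert-butyl{[(R)-4-((E)-5-bromo-3-methylpent-3-en-1-yn-1-yl)-3,5,5-trimethylcyclohex-3-en-1-yl]oxy}dimethylsilane
Product: 14 diethyl {(E)-5-[(R)-4-(tert-butyldimethylsilyloxy)-2,6,6-trimethylcyclohex-1-en-1-yl]-3-methylpent-2-en-4-yn-1-yl}phosphonate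
Conditions: P(OEt)3 (neat), 90 °C; excess phosphite removed in vacuo
Reagents that add atoms: triethyl phosphite, CCOP(OCC)OCC
Why: Michaelis–Arbuzov reaction of a primary allylic bromide should give the phosphonate by direct substitution at the unhindered CH2 terminus.

Step 10
Reactants: 14 diethyl {(E)-5-[(R)-4-(tert-butyldimethylsilyloxy)-2,6,6-trimethylcyclohex-1-en-1-yl]-3-methylpent-2-en-4-yn-1-yl}phosphonate; 4 (E)-3-iodo-2-methylprop-2-enal
Product: 16 tert-butyl{[(R)-4-((3E,5E,7E)-8-iodo-3,7-dimethylocta-3,5,7-trien-1-yn-1-yl)-3,5,5-trimethylcyclohex-3-en-1-yl]oxy}dimethylsilane, via phosphonate anion 15 (not isolated)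
Conditions: NaN(SiMe3)2, THF, −78 °C; then 4, −78 to 0 °C, dark
Reagents that add atoms: sodium bis(trimethylsilyl)amide, [Na+].C[Si](C)(C)[N-][Si](C)(C)C (sodium of 15 only)
Why: Horner–Wadsworth–Emmons olefination of the stabilised allylic phosphonate anion with the enal should form the new disubstituted alkene E, and generating the anion cold and trapping it at once should preserve the E alkene beside the alkyne.

Step 11
Reactants: 16 tert-butyl{[(R)-4-((3E,5E,7E)-8-iodo-3,7-dimethylocta-3,5,7-trien-1-yn-1-yl)-3,5,5-trimethylcyclohex-3-en-1-yl]oxy}dimethylsilane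
Product: 17 (R)-4-[(3E,5E,7E)-8-iodo-3,7-dimethylocta-3,5,7-trien-1-yn-1-yl]-3,5,5-trimethylcyclohex-3-en-1-ol
Conditions: Bu4NF, THF, 0 °C to rt, dark
Reagents that add atoms: none
Why: Fluoride cleavage of the silyl ether frees the secondary alcohol with retention at carbon and does not affect the alkenyl iodide or the trienyne.

Step 12
Reactants: 18 2-ethynyl-4,4,5,5-tetramethyl-1,3,2-dioxaborolane
Product: 19 (E)-tributyl[2-(4,4,5,5-tetramethyl-1,3,2-dioxaborolan-2-yl)vinyl]stannane
Conditions: Bu3SnH (1.05 equiv), AIBN (cat.), toluene, 80 °C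
Reagents that add atoms: tributyltin hydride, CCCC[SnH](CCCC)CCCC
Why: In this radical hydrostannation the stannyl radical adds to the unsubstituted alkyne carbon to give a boron-stabilised vinyl radical, and reversible addition–elimination of tin radicals should funnel the adduct to the thermodynamically favoured E isomer.

Step 13
Reactants: 6 (3E,5E,7E)-8-iodo-3,7-dimethylocta-3,5,7-trien-2-one; 19 (E)-tributyl[2-(4,4,5,5-tetramethyl-1,3,2-dioxaborolan-2-yl)vinyl]stannane; 17 (R)-4-[(3E,5E,7E)-8-iodo-3,7-dimethylocta-3,5,7-trien-1-yn-1-yl]-3,5,5-trimethylcyclohex-3-en-1-ol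
Product: 21 CNP0167252.1 [(3E,5E,7E,9E,11E,13E,15E)-18-((R)-4-hydroxy-2,6,6-trimethylcyclohex-1-en-1-yl)-3,7,12,16-tetramethyloctadeca-3,5,7,9,11,13,15-heptaen-17-yn-2-one], via tetraenyl boronate 20 (not isolated)
Conditions: 6 (1.0 equiv), 19 (1.05 equiv), PdCl2(MeCN)2 (5 mol %), degassed DMF, rt, dark; then 17 (0.95 equiv), 2 M aq K3PO4 (3 equiv), THF, rt; aq KF work-up, chromatography and crystallisation in dim light
Reagents that add atoms: none
Why: A small part of the stannane reduces the divalent palladium precatalyst to zerovalent palladium, which inserts into the C–I bond of 6; transmetalation then occurs at tin only, because the neutral pinacol boronate does not transfer its vinyl group without base, and reductive elimination forms C8–C9 to give boronate 20. Adding 17 and aqueous K3PO4 converts 20 into a borate, and the same catalyst runs the Suzuki–Miyaura cycle (oxidative addition into the C–I bond of 17, transmetalation from boron, reductive elimination) to form C10–C11. The closest known reaction type is the one-pot Stille then Suzuki–Miyaura coupling of tin–boron bis-metallated alkenes and dienes with two different alkenyl iodides for polyene assembly. No ring is closed and no stereocentre is formed, and the (R)-carbinol carbon of ring A is a spectator. The step needs tin to react before boron and all seven E alkenes to be retained; the base-free first stage secures the former, and the stereoretentive elementary steps at sp2 carbon, together with room temperature, short reaction time and exclusion of light, should secure the latter, in particular at C15=C16 beside the alkyne. Neither the ketone of 6 nor the free hydroxyl of 17 should interfere with either cycle, so the coupling should end at the unprotected target.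

**Compound list**

1 | propargyl alcohol | C#CCO | starting material
2 | dimethylaluminium (E)-3-(dimethylalumanyl)-2-methylprop-2-en-1-olate (alkenylalane) | C[Al](C)OC/C(C)=C/[Al](C)C | intermediate (not isolated)
3 | (E)-3-iodo-2-methylprop-2-en-1-ol | OC/C(C)=C/I | intermediate
4 | (E)-3-iodo-2-methylprop-2-enal | O=C/C(C)=C/I | intermediate
5 | (2E,4E)-5-iodo-4-methylpenta-2,4-dienal | O=C/C=C/C(C)=C/I | intermediate
6 | (3E,5E,7E)-8-iodo-3,7-dimethylocta-3,5,7-trien-2-one | CC(=O)/C(C)=C/C=C/C(C)=C/I | intermediate
7 | (4R,6R)-actinol, (4R,6R)-4-hydroxy-2,2,6-trimethylcyclohexanone | O=C1[C@H](C)C[C@@H](O)CC1(C)C | starting material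
8 | (4R,6R)-4-(tert-butyldimethylsilyloxy)-2,2,6-trimethylcyclohexanone | O=C1[C@H](C)C[C@@H](O[Si](C)(C)C(C)(C)C)CC1(C)C | intermediate
9 | lithium (R)-4-(tert-butyldimethylsilyloxy)-2,6,6-trimethylcyclohex-1-en-1-olate (lithium enolate) | [Li+].[O-]C1=C(C)C[C@@H](O[Si](C)(C)C(C)(C)C)CC1(C)C | intermediate (not isolated)
10 | (R)-4-(tert-butyldimethylsilyloxy)-2,6,6-trimethylcyclohex-1-en-1-yl trifluoromethanesulfonate | O=S(=O)(OC1=C(C)C[C@@H](O[Si](C)(C)C(C)(C)C)CC1(C)C)C(F)(F)F | intermediate
11 | (E)-3-methylpent-2-en-4-yn-1-ol | C#C/C(C)=C/CO | starting material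
12 | (E)-5-[(R)-4-(tert-butyldimethylsilyloxy)-2,6,6-trimethylcyclohex-1-en-1-yl]-3-methylpent-2-en-4-yn-1-ol | OC/C=C(\C)C#CC1=C(C)C[C@@H](O[Si](C)(C)C(C)(C)C)CC1(C)C | intermediate
13 | tert-butyl{[(R)-4-((E)-5-bromo-3-methylpent-3-en-1-yn-1-yl)-3,5,5-trimethylcyclohex-3-en-1-yl]oxy}dimethylsilane | BrC/C=C(\C)C#CC1=C(C)C[C@@H](O[Si](C)(C)C(C)(C)C)CC1(C)C | intermediate
14 | diethyl {(E)-5-[(R)-4-(tert-butyldimethylsilyloxy)-2,6,6-trimethylcyclohex-1-en-1-yl]-3-methylpent-2-en-4-yn-1-yl}phosphonate | CCOP(=O)(OCC)C/C=C(\C)C#CC1=C(C)C[C@@H](O[Si](C)(C)C(C)(C)C)CC1(C)C | intermediate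
15 | sodium salt of the α-carbanion of phosphonate 14 (phosphonate anion) | [Na+].CCOP(=O)(OCC)[CH-]/C=C(\C)C#CC1=C(C)C[C@@H](O[Si](C)(C)C(C)(C)C)CC1(C)C | intermediate (not isolated)
16 | tert-butyl{[(R)-4-((3E,5E,7E)-8-iodo-3,7-dimethylocta-3,5,7-trien-1-yn-1-yl)-3,5,5-trimethylcyclohex-3-en-1-yl]oxy}dimethylsilane | I/C=C(C)/C=C/C=C(\C)C#CC1=C(C)C[C@@H](O[Si](C)(C)C(C)(C)C)CC1(C)C | intermediate
17 | (R)-4-[(3E,5E,7E)-8-iodo-3,7-dimethylocta-3,5,7-trien-1-yn-1-yl]-3,5,5-trimethylcyclohex-3-en-1-ol | I/C=C(C)/C=C/C=C(\C)C#CC1=C(C)C[C@@H](O)CC1(C)C | intermediate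
18 | 2-ethynyl-4,4,5,5-tetramethyl-1,3,2-dioxaborolane | C#CB1OC(C)(C)C(C)(C)O1 | starting material
19 | (E)-tributyl[2-(4,4,5,5-tetramethyl-1,3,2-dioxaborolan-2-yl)vinyl]stannane | CCCC[Sn](CCCC)(CCCC)/C=C/B1OC(C)(C)C(C)(C)O1 | intermediate
20 | (3E,5E,7E,9E)-3,7-dimethyl-10-(4,4,5,5-tetramethyl-1,3,2-dioxaborolan-2-yl)deca-3,5,7,9-tetraen-2-one (tetraenyl boronate) | CC(=O)/C(C)=C/C=C/C(C)=C/C=C/B1OC(C)(C)C(C)(C)O1 | intermediate (not isolated)
21 | CNP0167252.1, (3E,5E,7E,9E,11E,13E,15E)-18-[(R)-4-hydroxy-2,6,6-trimethylcyclohex-1-en-1-yl]-3,7,12,16-tetramethyloctadeca-3,5,7,9,11,13,15-heptaen-17-yn-2-one | CC(=O)/C(C)=C/C=C/C(C)=C/C=C/C=C(C)/C=C/C=C(\C)C#CC1=C(C)C[C@@H](O)CC1(C)C | target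

**Step count**

Total: 13 steps. Longest linear sequence: 8 steps, from 7 to 21 (steps 5 to 11 and 13).

**Steps most likely to fail**

Step 13. Three processes threaten it. Boron may transfer early, or the stannane may homocouple while the divalent palladium precatalyst is being reduced. The boronate 20 may be protodeboronated once base is present. The polyene may isomerise from E to Z on palladium or in light, most easily at C15=C16 beside the alkyne. The fallback gives up the tin–boron reagent for two separate base-free Stille couplings. It sets out from 6 and 17 and comes back at 21. Iodide 6 would be coupled with an excess of commercial (E)-1,2-bis(tributylstannyl)ethene, CCCC[Sn](CCCC)(CCCC)/C=C/[Sn](CCCC)(CCCC)CCCC, using PdCl2(MeCN)2 in DMF at rt. This should give (3E,5E,7E,9E)-3,7-dimethyl-10-(tributylstannyl)deca-3,5,7,9-tetraen-2-one F1, isolated quickly on triethylamine-deactivated silica. A second Stille coupling of F1 with 17 (Pd2(dba)3, AsPh3, DMF, rt, dark) should then give 21.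

Step 10. The trisubstituted alkene beside the alkyne may lose its E geometry by rotation within the delocalised carbanion. E selectivity at the new alkene may be incomplete, and the anion may attack through its γ-carbon. The fallback reverses the polarity, so that the enyne alkene is never part of a carbanion. It sets out from 12 and from 3 and comes back at 16. MnO2 in CH2Cl2 should oxidise 12 to (E)-5-[(R)-4-(tert-butyldimethylsilyloxy)-2,6,6-trimethylcyclohex-1-en-1-yl]-3-methylpent-2-en-4-ynal F2. In parallel, 3 would be brominated (CBr4, PPh3) to (E)-3-bromo-1-iodo-2-methylprop-1-ene F3 and heated with P(OEt)3 to give diethyl [(E)-3-iodo-2-methylprop-2-en-1-yl]phosphonate F4. Deprotonation with NaN(SiMe3)2 in THF at −78 °C should give the sodium salt of the F4 carbanion F5, and its Horner–Wadsworth–Emmons reaction with F2 should give 16.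

Step 12. Radical addition may proceed with incomplete regio- and stereocontrol, leaving Z and α-stannyl isomers that are hard to remove, and the product may be protodestannylated during purification. The fallback takes the E geometry from a commercial reagent instead of creating it. It replaces 18, consumes no numbered compound of the route, and comes back at 19. One tin–lithium exchange on (E)-1,2-bis(tributylstannyl)ethene (n-BuLi, THF, −78 °C) should give (E)-2-(tributylstannyl)vinyllithium F6. Trapping with 2-isopropoxy-4,4,5,5-tetramethyl-1,3,2-dioxaborolane, CC(C)OB1OC(C)(C)C(C)(C)O1, and an aq NH4Cl quench should then give 19.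

**Further compounds**

F1 | step 13 | (3E,5E,7E,9E)-3,7-dimethyl-10-(tributylstannyl)deca-3,5,7,9-tetraen-2-one | CC(=O)/C(C)=C/C=C/C(C)=C/C=C/[Sn](CCCC)(CCCC)CCCC
F2 | step 10 | (E)-5-[(R)-4-(tert-butyldimethylsilyloxy)-2,6,6-trimethylcyclohex-1-en-1-yl]-3-methylpent-2-en-4-ynal | O=C/C=C(\C)C#CC1=C(C)C[C@@H](O[Si](C)(C)C(C)(C)C)CC1(C)C
F3 | step 10 | (E)-3-bromo-1-iodo-2-methylprop-1-ene | BrC/C(C)=C/I
F4 | step 10 | diethyl [(E)-3-iodo-2-methylprop-2-en-1-yl]phosphonate | CCOP(=O)(OCC)C/C(C)=C/I
F5 | step 10 | sodium salt of the α-carbanion of phosphonate F4 | [Na+].CCOP(=O)(OCC)[CH-]/C(C)=C/I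
F6 | step 12 | (E)-2-(tributylstannyl)vinyllithium | [Li]/C=C/[Sn](CCCC)(CCCC)CCCC
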